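**Retrosynthetic overview**
1. The target is a symmetrical, tetra-ortho-substituted biaryl, so the one strategic disconnection is the aryl–aryl bond, giving two identical 2-iodo-3,4,5-trimethoxyphenylacetone halves (Ullmann reductive homocoupling).
2. The enolisable ketones are masked as 1,3-dioxolanes for the copper coupling and released in the acidic work-up of the same step.
3. The iodide comes from ring iodination of commercial 3,4,5-trimethoxyphenylacetone, whose only free ring positions (C2/C6) are equivalent.
4. No carbocyclic ring is built: both arenes are bought, the temporary dioxolane rings are formed in step 2 and opened in step 3, and the biaryl bond is made last.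

Assumption: the SMILES carries no stereodescriptor and the only stereo element is the hindered biaryl axis, so the compound is made as the racemate and no stereocentre has to be set.

**Step 1**
Reactants: 1 1-(3,4,5-trimethoxyphenyl)propan-2-one
Product: 2 1-(2-iodo-3,4,5-trimethoxyphenyl)propan-2-one
Conditions: NIS (1.05 equiv), CF3CO2H (0.3 equiv), MeCN, 0 °C to rt, dark; aq. Na2S2O3 work-up
Reagents that add atoms: N-iodosuccinimide, O=C1CCC(=O)N1I
Why: Electrophilic aromatic iodination with acid-activated NIS hits the free ring position ortho/para to methoxy groups, which is far more nucleophilic than the ketone enol, so mono-iodination gives 2 and no stereocentre is formed.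

**Step 2**
Reactants: 2 1-(2-iodo-3,4,5-trimethoxyphenyl)propan-2-one
Product: 3 2-[(2-iodo-3,4,5-trimethoxyphenyl)methyl]-2-methyl-1,3-dioxolane
Conditions: HOCH2CH2OH (5 equiv), p-TsOH·H2O (5 mol%), toluene, reflux, Dean–Stark; NaHCO3 wash
Reagents that add atoms: ethylene glycol, OCCO
Why: Acid-catalysed ketalisation driven by azeotropic water removal masks the enolisable ketone, which could otherwise undergo copper-enolate O-arylation to a benzofuran or aldol condensation in the hot coupling, while the aryl iodide and methyl ethers are inert.

**Step 3**
Reactants: 3 2-[(2-iodo-3,4,5-trimethoxyphenyl)methyl]-2-methyl-1,3-dioxolane (two molecules)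
Product: 5 (±)-1,1'-(4,4',5,5',6,6'-hexamethoxy[1,1'-biphenyl]-2,2'-diyl)bis(propan-2-one), via bis-dioxolane biaryl 4 (not isolated)
Conditions: activated Cu powder (8 equiv), neat, 230 °C, Ar; CH2Cl2/Celite filtration; then 2 M aq. HCl, THF, rt
Reagents that add atoms: water, O
Why: Classical Ullmann reductive homocoupling of the aryl iodide on zerovalent copper forges the tetra-ortho-substituted biaryl bond between two identical halves (the axis forms as the racemate), and acid-catalysed ketal hydrolysis in the work-up releases both ketones.

**Compound list**
1 | 1-(3,4,5-trimethoxyphenyl)propan-2-one | COc1cc(CC(C)=O)cc(OC)c1OC | starting material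
2 | 1-(2-iodo-3,4,5-trimethoxyphenyl)propan-2-one | Ic1c(CC(C)=O)cc(OC)c(OC)c1OC | intermediate
3 | 2-[(2-iodo-3,4,5-trimethoxyphenyl)methyl]-2-methyl-1,3-dioxolane | Ic1c(CC2(C)OCCO2)cc(OC)c(OC)c1OC | intermediate
4 | (±)-2,2'-[(4,4',5,5',6,6'-hexamethoxy[1,1'-biphenyl]-2,2'-diyl)bis(methylene)]bis(2-methyl-1,3-dioxolane) (bis-dioxolane biaryl) | COc1cc(CC2(C)OCCO2)c(-c2c(CC3(C)OCCO3)cc(OC)c(OC)c2OC)c(OC)c1OC | intermediate
5 | (±)-1,1'-(4,4',5,5',6,6'-hexamethoxy[1,1'-biphenyl]-2,2'-diyl)bis(propan-2-one) | COc1cc(CC(C)=O)c(-c2c(CC(C)=O)cc(OC)c(OC)c2OC)c(OC)c1OC | target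

**Totals**
Total step count: 3. Longest linear sequence: 3 (fully linear; the two halves are joined in step 3).

**Steps most likely to fail, with fallbacks**

Step 3 (most at risk). The iodide is electron-rich and di-ortho-substituted, so protodeiodination can compete with coupling, and the ketal must survive 230 °C. The fallback sets out from 3 and replaces the reductive homocoupling by a cross-coupling of two differently activated halves. Part of 3 is borylated (B2pin2, Pd2(dba)3, XPhos, KOAc, dioxane, 100 °C) to the aryl boronate 2-{2,3,4-trimethoxy-6-[(2-methyl-1,3-dioxolan-2-yl)methyl]phenyl}-4,4,5,5-tetramethyl-1,3,2-dioxaborolane F1. F1 is then joined to the remaining 3 by Suzuki–Miyaura coupling (Pd2(dba)3, SPhos, K3PO4, toluene/H2O, 100 °C), a zerovalent palladium/biarylphosphine system suited to tetra-ortho-substituted biaryls. This comes back to the route at 4, which is hydrolysed with aqueous HCl as in step 3 to give 5.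

Step 1. The benzylic ketone may be iodinated at the alpha carbon, or the ring may take a second iodine at C6. The fallback sets out from 1 and drops the halide altogether. Compound 1 is dimerised by oxidative dehydrogenative biaryl coupling through its arene radical cation (PhI(OCOCF3)2 0.55 equiv, BF3·OEt2, CH2Cl2, −40 °C; MoCl5 in CH2Cl2 at 0 °C as the alternative oxidant). Coupling can only occur at the free C2/C6 position, para to a methoxy group. This comes back to the route directly at 5 and passes through no new compound (none F0).

Step 2. The electron-rich aryl iodide may lose iodine under hot acid, or ketalisation may stall. The fallback sets out from 1 and reverses the order of protection and halogenation. The halogen-free ketone 1 is ketalised first (ethylene glycol, p-TsOH·H2O, toluene, Dean–Stark) to 2-methyl-2-[(3,4,5-trimethoxyphenyl)methyl]-1,3-dioxolane F2. F2 is then iodinated on the ring under acid-free conditions (NIS, dry MeCN, rt to 50 °C; or I2/CF3CO2Ag with solid NaHCO3 in CHCl3). This comes back to the route at 3.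

**Further compounds**
F1 | step 3 | 2-{2,3,4-trimethoxy-6-[(2-methyl-1,3-dioxolan-2-yl)methyl]phenyl}-4,4,5,5-tetramethyl-1,3,2-dioxaborolane | CC1(C)OB(OC1(C)C)c1c(CC2(C)OCCO2)cc(OC)c(OC)c1OC
F0 | step 1 | none | none
F2 | step 2 | 2-methyl-2-[(3,4,5-trimethoxyphenyl)methyl]-1,3-dioxolane | COc1cc(CC2(C)OCCO2)cc(OC)c1OC
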